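**Plan**

- Retrosynthesis cuts the two ester C1–O9 bonds of the C2-symmetric twenty-membered diolide to one hydroxy acid (numbered C1 carboxyl to C10, the CH2 on the oxazole). Further cuts are C4=C5 (back to an enyne), C3–C4 (Sonogashira), alkyne carbon C4 (aldehyde homologation) and C5–C6/C6–C7 (Wittig).
- The last cut is the oxazole ring at C4–C5 and O1–C2. Each oxazole is substituted only at C5 (C2–H and C4–H free) and its C5 is tied through the C10 methylene to the C9 carbinol, C8 and C7. Oxazole C5–C10–C9–C8–C7–O is therefore the acyl chain of a six-membered δ-lactone: the lactone carbonyl carbon and oxygen become oxazole C5 and O1, and C4, N3 and C2 come from methyl isocyanide.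
- Forward order of rings: δ-lactone (step 4), oxazole by opening that lactone (step 7), chain growth from C7 to C4, C3–C4 coupling, semireduction, and the macrocycle last by head-to-tail cyclodimerisation (step 18).
- Stereochemistry: C8 from (R)-Roche ester; C9 from catalyst-controlled hydrogenation with the (S)-BINAP ruthenium catalyst; the 2Z alkene from anti-carbomagnesiation of propargyl alcohol; the 4Z alkene from syn semireduction of the enyne.

Key step: step 7

Remark: the target is read from the SMILES as the all-(Z), (8R,9R) head-to-tail dimer in both halves; in the δ-lactone this corresponds to silyloxy and methyl groups trans on the ring (syn in the open chain).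

**Route**

Step 1
Reactants: 1 methyl (R)-3-hydroxy-2-methylpropanoate
Product: 2 methyl (R)-3-(benzyloxy)-2-methylpropanoate
Conditions: BnOC(=NH)CCl3, TfOH (cat.), CH2Cl2/cyclohexane, 0 °C → rt
Reagents that add atoms: benzyl 2,2,2-trichloroacetimidate, ClC(Cl)(Cl)C(=N)OCc1ccccc1
Why: Acid-catalysed O-benzylation with the trichloroacetimidate etherifies the primary alcohol without base, so the enolisable stereocentre (future C8) is not epimerised.

Step 2
Reactants: 2 methyl (R)-3-(benzyloxy)-2-methylpropanoate; 3 tert-butyl acetate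
Product: 5 tert-butyl (4R)-5-(benzyloxy)-4-methyl-3-oxopentanoate, via lithium enolate of tert-butyl acetate 4 (not isolated)
Conditions: LiN(iPr)2 (3 equiv), 3 (3.2 equiv), THF, −78 °C; then 2, −78 → −20 °C; aq. NH4Cl
Reagents that add atoms: none
Why: Crossed Claisen condensation in which excess enolate 4 acylates on the methyl ester and the product rests as its doubly stabilised enolate until the quench, which shields the neighbouring stereocentre from epimerisation.

Step 3
Reactants: 5 tert-butyl (4R)-5-(benzyloxy)-4-methyl-3-oxopentanoate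
Product: 6 tert-butyl (3R,4R)-5-(benzyloxy)-3-hydroxy-4-methylpentanoate
Conditions: H2 (50 bar), RuCl2[(S)-BINAP](dmf)n (1 mol %), MeOH, 50 °C
Reagents that add atoms: none
Why: Noyori asymmetric hydrogenation of a β-keto ester, in which the (S)-BINAP catalyst delivers hydrogen under catalyst control to the ketone face that gives the (3R) carbinol (the facial sense that gives (S)-3-hydroxybutanoate from acetoacetate, the descriptor differing only through CIP priorities), so C9 is set syn to the C8 methyl group while the benzyl ether is inert to the homogeneous catalyst.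

Step 4
Reactants: 6 tert-butyl (3R,4R)-5-(benzyloxy)-3-hydroxy-4-methylpentanoate
Product: 8 (4R,5R)-4-hydroxy-5-methyloxan-2-one, via tert-butyl (3R,4R)-3,5-dihydroxy-4-methylpentanoate 7 (not isolated)
Conditions: H2 (1 atm), Pd/C, EtOAc, rt; filter; then CF3CO2H, CH2Cl2, 0 °C → rt
Reagents that add atoms: none
Why: Hydrogenolysis of the benzyl ether frees the primary alcohol, and acid-mediated cleavage of the tert-butyl ester with lactonisation closes the six-membered ring through that primary hydroxyl, leaving the secondary alcohol free and both stereocentres untouched.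

Step 5
Reactants: 8 (4R,5R)-4-hydroxy-5-methyloxan-2-one
Product: 9 (4R,5R)-4-[(tert-butyldimethylsilyl)oxy]-5-methyloxan-2-one
Conditions: TBSCl, imidazole, DMF, rt
Reagents that add atoms: tert-butyldimethylsilyl chloride, CC(C)(C)[Si](C)(C)Cl
Why: Standard imidazole-mediated silylation of a secondary alcohol, mild enough not to dehydrate the β-hydroxy lactone.

Step 6
Reactants: 10 N-methylformamide
Product: 11 methyl isocyanide
Conditions: TsCl, quinoline, 75 °C, reduced pressure, product distilled into a cold trap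
Reagents that add atoms: none
Why: Dehydration of an N-monosubstituted formamide with a sulfonyl chloride and a tertiary amine is the classical isocyanide synthesis, and the high-boiling base lets the volatile isocyanide distil out as it forms.

Step 7
Reactants: 9 (4R,5R)-4-[(tert-butyldimethylsilyl)oxy]-5-methyloxan-2-one; 11 methyl isocyanide
Product: 15 (2R,3R)-3-[(tert-butyldimethylsilyl)oxy]-2-methyl-4-(1,3-oxazol-5-yl)butan-1-ol, via lithiomethyl isocyanide 12 (not isolated), via dilithium isocyano enolate alkoxide 13 (not isolated), via 2-lithiooxazole alkoxide 14 (not isolated)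
Conditions: 11 (2.3 equiv), n-BuLi (2.2 equiv), THF, −78 °C; then 9, −78 °C; AcOH, −78 °C → rt
Reagents that add atoms: none
Why: This is the Schöllkopf oxazole synthesis applied to a lactone: carbanion 12 adds to the carbonyl of 9 (oxazole C4–C5 bond), the tetrahedral adduct collapses with cleavage of the ring C–O bond to an α-isocyano ketone, and a second equivalent of 12 deprotonates it to enolate 13. The enolate oxygen then attacks the isocyanide carbon in a 5-endo-dig closure (O1–C2 bond) to give 14, and acetic acid protonates C2 and the C7 alkoxide. No stereocentre is formed, and C8 and C9 are not α to the carbonyl, so they are not touched. The step needs carbonyl addition to outrun α-deprotonation of the lactone, which would expel the C9 silyloxy group; the small carbanion at −78 °C, the high electrophilicity of a δ-lactone and the pseudo-equatorial, poorly aligned silyloxy group of the trans-disubstituted ring should favour addition. After ring opening the ketone enolises only towards the isocyanide-bearing carbon, so β-elimination stays suppressed, and keeping the lithium alkoxide cold until the acid quench should prevent silyl transfer from O9 to O7.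

Step 8
Reactants: 15 (2R,3R)-3-[(tert-butyldimethylsilyl)oxy]-2-methyl-4-(1,3-oxazol-5-yl)butan-1-ol
Product: 17 ethyl (2E,4R,5R)-5-[(tert-butyldimethylsilyl)oxy]-4-methyl-6-(1,3-oxazol-5-yl)hex-2-enoate, via (2S,3R)-3-[(tert-butyldimethylsilyl)oxy]-2-methyl-4-(1,3-oxazol-5-yl)butanal 16 (not isolated)
Conditions: Dess–Martin periodinane, CH2Cl2, 0 °C → rt; then Ph3P=CHCO2Et, rt
Reagents that add atoms: ethyl (triphenylphosphoranylidene)acetate, CCOC(=O)C=P(c1ccccc1)(c1ccccc1)c1ccccc1
Why: One-pot Dess–Martin oxidation and Wittig olefination, in which the stabilised ylide traps the α-branched aldehyde 16 as it forms so that C8 should not epimerise (the alkene geometry is irrelevant after step 9).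

Step 9
Reactants: 17 ethyl (2E,4R,5R)-5-[(tert-butyldimethylsilyl)oxy]-4-methyl-6-(1,3-oxazol-5-yl)hex-2-enoate
Product: 18 ethyl (4R,5R)-5-[(tert-butyldimethylsilyl)oxy]-4-methyl-6-(1,3-oxazol-5-yl)hexanoate
Conditions: H2 (1 atm), Pd/C, EtOAc, rt
Reagents that add atoms: none
Why: Heterogeneous catalytic hydrogenation saturates the conjugated alkene, while the aromatic oxazole and the silyl ether are not affected at atmospheric pressure in a non-protic solvent.

Step 10
Reactants: 18 ethyl (4R,5R)-5-[(tert-butyldimethylsilyl)oxy]-4-methyl-6-(1,3-oxazol-5-yl)hexanoate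
Product: 19 (4R,5R)-5-[(tert-butyldimethylsilyl)oxy]-4-methyl-6-(1,3-oxazol-5-yl)hexanal
Conditions: iBu2AlH (1.1 equiv), CH2Cl2, −78 °C; aq. potassium sodium tartrate
Reagents that add atoms: none
Why: Partial reduction of an ester with iBu2AlH at −78 °C stops at the aluminium hemiacetal, which releases the aldehyde only on work-up.

Step 11
Reactants: 19 (4R,5R)-5-[(tert-butyldimethylsilyl)oxy]-4-methyl-6-(1,3-oxazol-5-yl)hexanal
Product: 20 5-[(2R,3R)-2-[(tert-butyldimethylsilyl)oxy]-3-methylhept-6-yn-1-yl]-1,3-oxazole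
Conditions: dimethyl (1-diazo-2-oxopropyl)phosphonate, K2CO3, MeOH, 0 °C → rt
Reagents that add atoms: dimethyl (1-diazo-2-oxopropyl)phosphonate, COP(=O)(OC)C(=[N+]=[N-])C(C)=O
Why: The Ohira–Bestmann variant of the Seyferth–Gilbert homologation turns the aldehyde into the terminal alkyne (adding C4) under mild carbonate conditions that leave the silyl ether and the remote stereocentres alone.

Step 12
Reactants: 21 propargyl alcohol
Product: 23 (Z)-3-iodo-2-methylprop-2-en-1-ol, via alkenylmagnesium alkoxide 22 (not isolated)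
Conditions: MeMgBr (2.5 equiv), CuI (10 mol %), THF/Et2O, −10 °C → rt; then I2, −20 °C → rt; aq. NH4Cl
Reagents that add atoms: methylmagnesium bromide, C[Mg]Br; iodine, II
Why: Copper-catalysed anti-carbomagnesiation of the propargylic alkoxide places methyl on C2 and magnesium on C3 cis to the oxymethyl group through a five-membered chelate, and iodinolysis with retention fixes the (Z) geometry of the later C2=C3 bond.

Step 13
Reactants: 23 (Z)-3-iodo-2-methylprop-2-en-1-ol
Product: 25 (Z)-3-iodo-2-methylprop-2-enoic acid, via (Z)-3-iodo-2-methylprop-2-enal 24 (not isolated)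
Conditions: MnO2, CH2Cl2, rt; filter; then NaClO2, NaH2PO4, 2-methyl-2-butene, t-BuOH/H2O, 0 °C → rt
Reagents that add atoms: sodium chlorite, [Na+].[O-]Cl=O
Why: Allylic oxidation with MnO2 followed at once by Pinnick oxidation reaches the acid without strong acid or base and without storing the labile (Z)-iodoenal 24, so the alkene geometry should be kept.

Step 14
Reactants: 25 (Z)-3-iodo-2-methylprop-2-enoic acid
Product: 26 2-(trimethylsilyl)ethyl (Z)-3-iodo-2-methylprop-2-enoate
Conditions: Me3SiCH2CH2OH, PPh3, DIAD, THF, 0 °C → rt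
Reagents that add atoms: 2-(trimethylsilyl)ethanol, C[Si](C)(C)CCO
Why: Mitsunobu esterification activates the alcohol and not the acid, so the (Z)-β-iodoacrylate is esterified without an acyl intermediate that could isomerise by addition–elimination.

Step 15
Reactants: 20 5-[(2R,3R)-2-[(tert-butyldimethylsilyl)oxy]-3-methylhept-6-yn-1-yl]-1,3-oxazole; 26 2-(trimethylsilyl)ethyl (Z)-3-iodo-2-methylprop-2-enoate
Product: 27 2-(trimethylsilyl)ethyl (2Z,8R,9R)-9-[(tert-butyldimethylsilyl)oxy]-2,8-dimethyl-10-(1,3-oxazol-5-yl)dec-2-en-4-ynoate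
Conditions: PdCl2(PPh3)2 (5 mol %), CuI (10 mol %), Et3N, THF (degassed), rt
Reagents that add atoms: none
Why: Sonogashira coupling of the terminal alkyne with the (Z)-vinyl iodide forms the C3–C4 bond at room temperature with retention of alkene geometry, and the oxazole C2–H is inert under these conditions.

Step 16
Reactants: 27 2-(trimethylsilyl)ethyl (2Z,8R,9R)-9-[(tert-butyldimethylsilyl)oxy]-2,8-dimethyl-10-(1,3-oxazol-5-yl)dec-2-en-4-ynoate
Product: 28 2-(trimethylsilyl)ethyl (2Z,4Z,8R,9R)-9-[(tert-butyldimethylsilyl)oxy]-2,8-dimethyl-10-(1,3-oxazol-5-yl)deca-2,4-dienoate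
Conditions: Zn dust activated with Cu(OAc)2 and AgNO3, MeOH/H2O (1:1), rt → 40 °C
Reagents that add atoms: none
Why: Boland semireduction with copper- and silver-activated zinc reduces the conjugated alkyne by syn delivery of two hydrogens to the (4Z) alkene and does not touch alkenes, and doing it while O9 is still silylated avoids any conjugate addition of a free C9 hydroxyl to the activated enyne.

Step 17
Reactants: 28 2-(trimethylsilyl)ethyl (2Z,4Z,8R,9R)-9-[(tert-butyldimethylsilyl)oxy]-2,8-dimethyl-10-(1,3-oxazol-5-yl)deca-2,4-dienoate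
Product: 29 (2Z,4Z,8R,9R)-9-hydroxy-2,8-dimethyl-10-(1,3-oxazol-5-yl)deca-2,4-dienoic acid
Conditions: Bu4NF (excess), THF, 0 °C → rt; aq. NH4Cl
Reagents that add atoms: none
Why: Fluoride-induced β-elimination cleaves the 2-(trimethylsilyl)ethyl ester and fluoride also removes the secondary silyl ether, so one reagent unmasks both ends of the seco acid without a hydroxide step that could isomerise the dienoate.

Step 18
Reactants: 29 (2Z,4Z,8R,9R)-9-hydroxy-2,8-dimethyl-10-(1,3-oxazol-5-yl)deca-2,4-dienoic acid (two molecules)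
Product: 32 (3Z,5Z,9R,10R,13Z,15Z,19R,20R)-3,9,13,19-tetramethyl-10,20-bis[(1,3-oxazol-5-yl)methyl]-1,11-dioxacycloicosa-3,5,13,15-tetraene-2,12-dione, via monomer mixed anhydride 30 (not isolated), via linear dimer mixed anhydride 31 (not isolated)
Conditions: 2,4,6-Cl3C6H2COCl, Et3N, THF, rt; then slow addition to DMAP, toluene, 40 °C (final concentration about 5 mM)
Reagents that add atoms: none
Why: Yamaguchi cyclodimerisation, in which mixed anhydride 30 first acylates the C9 hydroxyl of a second molecule and the linear dimer 31 then closes head-to-tail to the twenty-membered diolide, a ring that should form faster than the strained ten-membered monolide, which would have to hold the (2Z,4Z)-dienoate out of plane.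

**Compound list**

1 | methyl (R)-3-hydroxy-2-methylpropanoate | OC[C@@H](C)C(=O)OC | starting material
2 | methyl (R)-3-(benzyloxy)-2-methylpropanoate | c1ccccc1COC[C@@H](C)C(=O)OC | intermediate
3 | tert-butyl acetate | CC(=O)OC(C)(C)C | starting material
4 | lithium enolate of tert-butyl acetate | [Li]OC(=C)OC(C)(C)C | intermediate
5 | tert-butyl (4R)-5-(benzyloxy)-4-methyl-3-oxopentanoate | c1ccccc1COC[C@@H](C)C(=O)CC(=O)OC(C)(C)C | intermediate
6 | tert-butyl (3R,4R)-5-(benzyloxy)-3-hydroxy-4-methylpentanoate | c1ccccc1COC[C@@H](C)[C@@H](CC(=O)OC(C)(C)C)O | intermediate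
7 | tert-butyl (3R,4R)-3,5-dihydroxy-4-methylpentanoate | OC[C@@H](C)[C@@H](CC(=O)OC(C)(C)C)O | intermediate
8 | (4R,5R)-4-hydroxy-5-methyloxan-2-one | C1[C@@H](C)[C@@H](CC(=O)O1)O | intermediate
9 | (4R,5R)-4-[(tert-butyldimethylsilyl)oxy]-5-methyloxan-2-one | C1[C@@H](C)[C@@H](CC(=O)O1)O[Si](C)(C)C(C)(C)C | intermediate
10 | N-methylformamide | CNC=O | starting material
11 | methyl isocyanide | C[N+]#[C-] | intermediate
12 | lithiomethyl isocyanide | [Li]C[N+]#[C-] | intermediate
13 | dilithium (4R,5R)-4-[(tert-butyldimethylsilyl)oxy]-1-isocyano-5-methylhex-1-ene-2,6-bis(olate) | [Li]OC[C@@H](C)[C@@H](CC(O[Li])=C[N+]#[C-])O[Si](C)(C)C(C)(C)C | intermediate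
14 | lithium (2R,3R)-3-[(tert-butyldimethylsilyl)oxy]-4-(2-lithio-1,3-oxazol-5-yl)-2-methylbutan-1-olate | [Li]OC[C@@H](C)[C@@H](Cc1cnc([Li])o1)O[Si](C)(C)C(C)(C)C | intermediate
15 | (2R,3R)-3-[(tert-butyldimethylsilyl)oxy]-2-methyl-4-(1,3-oxazol-5-yl)butan-1-ol | OC[C@@H](C)[C@@H](Cc1cnco1)O[Si](C)(C)C(C)(C)C | intermediate
16 | (2S,3R)-3-[(tert-butyldimethylsilyl)oxy]-2-methyl-4-(1,3-oxazol-5-yl)butanal | O=C[C@@H](C)[C@@H](Cc1cnco1)O[Si](C)(C)C(C)(C)C | intermediate
17 | ethyl (2E,4R,5R)-5-[(tert-butyldimethylsilyl)oxy]-4-methyl-6-(1,3-oxazol-5-yl)hex-2-enoate | CCOC(=O)/C=C/[C@@H](C)[C@@H](Cc1cnco1)O[Si](C)(C)C(C)(C)C | intermediate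
18 | ethyl (4R,5R)-5-[(tert-butyldimethylsilyl)oxy]-4-methyl-6-(1,3-oxazol-5-yl)hexanoate | CCOC(=O)CC[C@@H](C)[C@@H](Cc1cnco1)O[Si](C)(C)C(C)(C)C | intermediate
19 | (4R,5R)-5-[(tert-butyldimethylsilyl)oxy]-4-methyl-6-(1,3-oxazol-5-yl)hexanal | O=CCC[C@@H](C)[C@@H](Cc1cnco1)O[Si](C)(C)C(C)(C)C | intermediate
20 | 5-[(2R,3R)-2-[(tert-butyldimethylsilyl)oxy]-3-methylhept-6-yn-1-yl]-1,3-oxazole | C#CCC[C@@H](C)[C@@H](Cc1cnco1)O[Si](C)(C)C(C)(C)C | intermediate
21 | propargyl alcohol (prop-2-yn-1-ol) | C#CCO | starting material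
22 | (Z)-[3-(bromomagnesiooxy)-2-methylprop-1-en-1-yl]magnesium bromide | Br[Mg]/C=C(/C)CO[Mg]Br | intermediate
23 | (Z)-3-iodo-2-methylprop-2-en-1-ol | I/C=C(/C)CO | intermediate
24 | (Z)-3-iodo-2-methylprop-2-enal | I/C=C(/C)C=O | intermediate
25 | (Z)-3-iodo-2-methylprop-2-enoic acid | I/C=C(/C)C(=O)O | intermediate
26 | 2-(trimethylsilyl)ethyl (Z)-3-iodo-2-methylprop-2-enoate | I/C=C(/C)C(=O)OCC[Si](C)(C)C | intermediate
27 | 2-(trimethylsilyl)ethyl (2Z,8R,9R)-9-[(tert-butyldimethylsilyl)oxy]-2,8-dimethyl-10-(1,3-oxazol-5-yl)dec-2-en-4-ynoate | C[Si](C)(C)CCOC(=O)/C(C)=C\C#CCC[C@@H](C)[C@@H](Cc1cnco1)O[Si](C)(C)C(C)(C)C | intermediate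
28 | 2-(trimethylsilyl)ethyl (2Z,4Z,8R,9R)-9-[(tert-butyldimethylsilyl)oxy]-2,8-dimethyl-10-(1,3-oxazol-5-yl)deca-2,4-dienoate | C[Si](C)(C)CCOC(=O)/C(C)=C\C=C/CC[C@@H](C)[C@@H](Cc1cnco1)O[Si](C)(C)C(C)(C)C | intermediate
29 | (2Z,4Z,8R,9R)-9-hydroxy-2,8-dimethyl-10-(1,3-oxazol-5-yl)deca-2,4-dienoic acid | OC(=O)/C(C)=C\C=C/CC[C@@H](C)[C@@H](Cc1cnco1)O | intermediate
30 | mixed anhydride of 29 with 2,4,6-trichlorobenzoic acid | Clc1cc(Cl)cc(Cl)c1C(=O)OC(=O)/C(C)=C\C=C/CC[C@@H](C)[C@@H](Cc2cnco2)O | intermediate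
31 | linear dimer: the acyl group of 29 on O9 of a second unit whose carboxyl is the 2,4,6-trichlorobenzoic mixed anhydride | Clc1cc(Cl)cc(Cl)c1C(=O)OC(=O)/C(C)=C\C=C/CC[C@@H](C)[C@@H](Cc2cnco2)OC(=O)/C(C)=C\C=C/CC[C@@H](C)[C@@H](Cc2cnco2)O | intermediate
32 | (3Z,5Z,9R,10R,13Z,15Z,19R,20R)-3,9,13,19-tetramethyl-10,20-bis[(1,3-oxazol-5-yl)methyl]-1,11-dioxacycloicosa-3,5,13,15-tetraene-2,12-dione | C/C1=C/C=C\CC[C@@H](C)[C@@H](Cc2cnco2)OC(=O)/C(C)=C\C=C/CC[C@@H](C)[C@@H](Cc2cnco2)OC1=O | target

**Totals**

Total step count: 18. Longest linear sequence: 14 steps (steps 1–5, 7–11, 15–18); steps 6 and 12–14 are side branches.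

**Steps most likely to fail**

1. Step 18. The intermolecular acylation may lose to ring closure of the monomer, or chain growth may continue past the dimer to cyclic trimers and linear oligomers. The activated (2Z)-acyl group may also drift to the (2E) isomer by reversible conjugate addition of DMAP. The fallback builds the ring stepwise; it sets out from 28 and comes back at 32. One part of 28 is treated briefly with (Me2N)3S+ Me3SiF2− in DMF at 0 °C, which should cleave the silylethyl ester ahead of the hindered secondary silyl ether and give (2Z,4Z,8R,9R)-9-[(tert-butyldimethylsilyl)oxy]-2,8-dimethyl-10-(1,3-oxazol-5-yl)deca-2,4-dienoic acid F1. A second part is treated with HF·pyridine in THF/pyridine to give 2-(trimethylsilyl)ethyl (2Z,4Z,8R,9R)-9-hydroxy-2,8-dimethyl-10-(1,3-oxazol-5-yl)deca-2,4-dienoate F2. Yamaguchi esterification of F1 with F2 at normal concentration, with only catalytic DMAP, should give the linear ester dimer F3. Bu4NF then removes both silicon groups to give the linear hydroxy acid dimer F4, and Yamaguchi macrolactonisation of F4 under high dilution is a purely intramolecular closure to 32.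

2. Step 7. The carbanion may deprotonate the lactone α to the carbonyl with loss of the C9 silyloxy group, the silyl group may move from O9 to the C7 alkoxide, or the cyclic tetrahedral adduct may fail to open. The fallback moves to an acyclic acyl donor with the C7 oxygen capped; it sets out from 9 and comes back at 15. Lactone 9 is opened with MeNH(OMe)·HCl and Me3Al in CH2Cl2 to (3R,4R)-3-[(tert-butyldimethylsilyl)oxy]-5-hydroxy-N-methoxy-N,4-dimethylpentanamide F5, which is silylated at once (Et3SiCl, imidazole) to (3R,4R)-3-[(tert-butyldimethylsilyl)oxy]-N-methoxy-N,4-dimethyl-5-[(triethylsilyl)oxy]pentanamide F6. Addition of 12 at −78 °C gives a chelated adduct that holds the ketone back until the quench and then releases (4R,5R)-4-[(tert-butyldimethylsilyl)oxy]-1-isocyano-5-methyl-6-[(triethylsilyl)oxy]hexan-2-one F7. Triethylamine in CH2Cl2 should cyclise this α-isocyano ketone to 5-[(2R,3R)-2-[(tert-butyldimethylsilyl)oxy]-3-methyl-4-[(triethylsilyl)oxy]butyl]-1,3-oxazole F8, and selective methanolysis of the primary triethylsilyl ether (pyridinium p-toluenesulfonate, MeOH, 0 °C) gives 15.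

3. Step 16. The zinc reduction may stall, may run on to over-reduced products, or may be accompanied by Z→E drift of the conjugated diene. The fallback forms the C3–C4 bond between two (Z)-alkenyl partners without any reduction; it sets out from 20 and comes back at 28. Rhodium-catalysed trans-hydroboration of alkyne 20 ([RhCl(cod)]2, P(iPr)3, Et3N, pinacolborane, cyclohexane, rt) should give 5-[(2R,3R,6Z)-2-[(tert-butyldimethylsilyl)oxy]-3-methyl-7-(4,4,5,5-tetramethyl-1,3,2-dioxaborolan-2-yl)hept-6-en-1-yl]-1,3-oxazole F9. Suzuki–Miyaura coupling of F9 with iodoacrylate 26 (Pd(PPh3)4, aqueous K3PO4, THF, rt) proceeds with retention at both alkenes and gives 28 directly, in place of steps 15 and 16.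

**Further compounds**

F1 | step 18 | (2Z,4Z,8R,9R)-9-[(tert-butyldimethylsilyl)oxy]-2,8-dimethyl-10-(1,3-oxazol-5-yl)deca-2,4-dienoic acid | OC(=O)/C(C)=C\C=C/CC[C@@H](C)[C@@H](Cc1cnco1)O[Si](C)(C)C(C)(C)C
F2 | step 18 | 2-(trimethylsilyl)ethyl (2Z,4Z,8R,9R)-9-hydroxy-2,8-dimethyl-10-(1,3-oxazol-5-yl)deca-2,4-dienoate | C[Si](C)(C)CCOC(=O)/C(C)=C\C=C/CC[C@@H](C)[C@@H](Cc1cnco1)O
F3 | step 18 | linear ester dimer (acyl group of F1 on O9 of F2; silyl ether at one end, silylethyl ester at the other) | C[Si](C)(C)CCOC(=O)/C(C)=C\C=C/CC[C@@H](C)[C@@H](Cc1cnco1)OC(=O)/C(C)=C\C=C/CC[C@@H](C)[C@@H](Cc1cnco1)O[Si](C)(C)C(C)(C)C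
F4 | step 18 | linear hydroxy acid dimer (seco acid of 32) | OC(=O)/C(C)=C\C=C/CC[C@@H](C)[C@@H](Cc1cnco1)OC(=O)/C(C)=C\C=C/CC[C@@H](C)[C@@H](Cc1cnco1)O
F5 | step 7 | (3R,4R)-3-[(tert-butyldimethylsilyl)oxy]-5-hydroxy-N-methoxy-N,4-dimethylpentanamide | OC[C@@H](C)[C@@H](CC(=O)N(C)OC)O[Si](C)(C)C(C)(C)C
F6 | step 7 | (3R,4R)-3-[(tert-butyldimethylsilyl)oxy]-N-methoxy-N,4-dimethyl-5-[(triethylsilyl)oxy]pentanamide | CC[Si](CC)(CC)OC[C@@H](C)[C@@H](CC(=O)N(C)OC)O[Si](C)(C)C(C)(C)C
F7 | step 7 | (4R,5R)-4-[(tert-butyldimethylsilyl)oxy]-1-isocyano-5-methyl-6-[(triethylsilyl)oxy]hexan-2-one | CC[Si](CC)(CC)OC[C@@H](C)[C@@H](CC(=O)C[N+]#[C-])O[Si](C)(C)C(C)(C)C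
F8 | step 7 | 5-[(2R,3R)-2-[(tert-butyldimethylsilyl)oxy]-3-methyl-4-[(triethylsilyl)oxy]butyl]-1,3-oxazole | CC[Si](CC)(CC)OC[C@@H](C)[C@@H](Cc1cnco1)O[Si](C)(C)C(C)(C)C
F9 | step 16 | 5-[(2R,3R,6Z)-2-[(tert-butyldimethylsilyl)oxy]-3-methyl-7-(4,4,5,5-tetramethyl-1,3,2-dioxaborolan-2-yl)hept-6-en-1-yl]-1,3-oxazole | CC1(C)OB(OC1(C)C)/C=C\CC[C@@H](C)[C@@H](Cc2cnco2)O[Si](C)(C)C(C)(C)C
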